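**Plan**

- **Cuts:** the two S–O bonds at O7 and O3' go first. O1–C2 (ring C) and C4a–C8a (ring A) are then cut in one operation. C4–C4a is cut last, which separates triacetic lactone from an arylpropiolic N-methoxy-N-methylamide made from methyl gallate.
- **Enabling feature:** ring A is a phloroglucinol (oxygen on C5, C7, C8a) acylated at C4a. C8a–C8–C7–C6–C5–C4a–C4–C3–C2 is therefore one unbranched chain with oxygen on every second carbon. The 2-pyranone hides C8a to C5 of this chain, and the C2–C3 alkyne hides the last 1,3-dicarbonyl unit.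
- **Forward order:** ring B is differentiated (Bn on O4' and O5', MOM on O3') and the chain is joined at C4–C4a. Ring A and then ring C close in one flask, followed by MOM removal, double sulfation and debenzylation.
- **Stereochemistry:** the target has no stereocentre and no configurable double bond, so nothing has to be set.

Key step: step 8

Assumption: the target is drawn as the free bis(hydrogen sulfate). Aryl hydrogen sulfates hydrolyse under their own acidity, so the sulfates are carried as sodium salts and the acid form is released only at the very end, in the cold.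

**Step 1**
Reactants: 1 methyl gallate; 2 benzyl bromide
Product: 3 methyl 3,4-bis(benzyloxy)-5-hydroxybenzoate
Conditions: BnBr (2.0 equiv), K2CO3, DMF, 0 °C to rt
Reagents that add atoms: benzyl bromide 2, BrCc1ccccc1
Why: Williamson etherification in which the 4-OH (para to the ester, most acidic) reacts first and the second benzyl goes to either of the two equivalent flanking hydroxyls, so limiting the bromide leaves one hydroxyl free and 3 should be separable from under- and over-alkylated material by chromatography.

**Step 2**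
Reactants: 3 methyl 3,4-bis(benzyloxy)-5-hydroxybenzoate
Product: 4 methyl 3,4-bis(benzyloxy)-5-(methoxymethoxy)benzoate
Conditions: MOMCl, iPr2NEt, CH2Cl2, 0 °C to rt
Reagents that add atoms: chloromethyl methyl ether (MOMCl), COCCl
Why: O-alkylation of the only free phenol (MOM protection) installs an acetal that tolerates hydride, organolithium and methoxide reagents and is orthogonal to the benzyl ethers.

**Step 3**
Reactants: 4 methyl 3,4-bis(benzyloxy)-5-(methoxymethoxy)benzoate
Product: 5 [3,4-bis(benzyloxy)-5-(methoxymethoxy)phenyl]methanol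
Conditions: LiAlH4, THF, 0 °C; H2O then aq NaOH
Reagents that add atoms: none
Why: Hydride reduction of an aromatic ester to the benzylic alcohol, to which benzyl and MOM ethers are inert.

**Step 4**
Reactants: 5 [3,4-bis(benzyloxy)-5-(methoxymethoxy)phenyl]methanol
Product: 6 3,4-bis(benzyloxy)-5-(methoxymethoxy)benzaldehyde
Conditions: activated MnO2, CH2Cl2, rt
Reagents that add atoms: none
Why: Heterogeneous MnO2 oxidation of a benzylic alcohol stops at the aldehyde under neutral conditions that spare the acetal.

**Step 5**
Reactants: 6 3,4-bis(benzyloxy)-5-(methoxymethoxy)benzaldehyde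
Product: 7 1,2-bis(benzyloxy)-5-(2,2-dibromoethenyl)-3-(methoxymethoxy)benzene
Conditions: CBr4, PPh3, CH2Cl2, 0 °C
Reagents that add atoms: carbon tetrabromide, BrC(Br)(Br)Br
Why: First stage of the Corey–Fuchs sequence (Ramirez dibromoolefination), a Wittig-type reaction of the dibromomethylene ylide that is routine for alkoxy-substituted benzaldehydes.

**Step 6**
Reactants: 7 1,2-bis(benzyloxy)-5-(2,2-dibromoethenyl)-3-(methoxymethoxy)benzene
Product: 9 3-[3,4-bis(benzyloxy)-5-(methoxymethoxy)phenyl]-N-methoxy-N-methylprop-2-ynamide, via lithium acetylide 8 (not isolated)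
Conditions: n-BuLi (2.1 equiv), THF, −78 °C; ClC(O)N(OMe)Me, −78 °C to rt
Reagents that add atoms: N-methoxy-N-methylcarbamoyl chloride, CON(C)C(=O)Cl
Why: Second stage of the Corey–Fuchs sequence, in which bromine–lithium exchange, Fritsch–Buttenberg–Wiechell rearrangement and deprotonation give acetylide 8, whose known carbamoylation delivers the propiolic amide without isolating the alkyne.

**Step 7**
Reactants: 9 3-[3,4-bis(benzyloxy)-5-(methoxymethoxy)phenyl]-N-methoxy-N-methylprop-2-ynamide; 10 4-hydroxy-6-methyl-2H-pyran-2-one (triacetic lactone)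
Product: 13 4-hydroxy-6-{4-[3,4-bis(benzyloxy)-5-(methoxymethoxy)phenyl]-2-oxobut-3-yn-1-yl}-2H-pyran-2-one, via dilithiated lactone 11 (not isolated), via tetrahedral adduct 12 (not isolated)
Conditions: 10, LDA (2.2 equiv per 10), THF–DMPU, −78 to −20 °C; 9, −78 °C; cannulate into cold 1 M HCl
Reagents that add atoms: none
Why: Claisen-type C-acylation of the lactone dianion at its 6-methyl carbon in the manner of the Weinreb ketone synthesis, where chelated adduct 12 persists until the inverse acid quench, so that over-addition, proton transfer from the acidic product and re-addition of the released (now protonated) amine to the ynone are all avoided.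

**Step 8**
Reactants: 13 4-hydroxy-6-{4-[3,4-bis(benzyloxy)-5-(methoxymethoxy)phenyl]-2-oxobut-3-yn-1-yl}-2H-pyran-2-one
Product: 16 2-[3,4-bis(benzyloxy)-5-(methoxymethoxy)phenyl]-5,7-dihydroxy-4H-chromen-4-one (4',5'-di-O-benzyl-3'-O-methoxymethyltricetin), via trioxo ester 14 (not isolated), via acylphloroglucinol ynone 15 (not isolated)
Conditions: Mg(OMe)2 (6 equiv), MeOH–THF, rt then reflux; cold 1 M HCl to pH 4
Reagents that add atoms: none
Why: Proposed new method: methoxide from Mg(OMe)2 opens the lactone carbonyl of 13 to the magnesium-chelated trioxo ester 14 (chain C1 = ester carbon, C9 = aryl-bearing alkyne carbon), whose C6 methylene, flanked by the C5 ketone and the C7 ynone carbonyl and destined to be C4a, acylates C1, the future C8a, in a Claisen condensation of the Dieckmann type, and loss of methanol followed by enolisation gives the acylphloroglucinol 15. Ring A therefore closes 6-exo-trig (enolate carbon onto an ester C=O that lies outside the new ring), and ring C closes 6-endo-dig when an ortho phenoxide of 15 adds to C9 and so makes O1–C2. The closest known reaction types are the base-induced rearrangement of 6-(2-oxoalkyl)-4-hydroxy-2-pyranones and of 3,5,7-trioxo esters with alkyl, aryl or styryl termini to acylphloroglucinols and the base-induced cyclisation of 2-hydroxyaryl ynones to flavones; new are the alkynyl ketone terminus carried through the folding and the union of both closures in one flask. The step needs Claisen folding to outrun aldol folding (C2 onto C7) and carbon conjugate addition (C4 onto C9), which should be secured by magnesium binding the C3, C5 and C7 oxygens as chelated enolates, so that no ketone is left as an aldol acceptor while the coordinated ester is held near C6, and by the electron-rich trioxygenated aryl group, which tempers the alkyne as a Michael acceptor. Two further channels lead to the same product: methoxide that adds to C9 at room temperature is displaced there by the phenoxide (addition–elimination, which also rules out 5-exo closure at C8), and an early attack of the C5 enolate oxygen on C9 merely closes ring C first, after which the vinylogous enolate can still acylate C1 through C6. No stereocentre is created, and because the two ortho hydroxyls of 15 are equivalent the second closure poses no regiochemical question.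

**Step 9**
Reactants: 16 4',5'-di-O-benzyl-3'-O-methoxymethyltricetin
Product: 17 2-[3,4-bis(benzyloxy)-5-hydroxyphenyl]-5,7-dihydroxy-4H-chromen-4-one (4',5'-di-O-benzyltricetin)
Conditions: aq 3 M HCl (cat.), MeOH–THF, 45 °C
Reagents that add atoms: none
Why: Acid-catalysed acetal exchange with methanol removes the MOM group while aryl benzyl ethers and the flavone core are stable to dilute acid.

**Step 10**
Reactants: 17 4',5'-di-O-benzyltricetin
Product: 19 disodium 4',5'-di-O-benzyltricetin 7,3'-disulfate, via bis(pyridinium) salt 18 (not isolated)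
Conditions: SO3·pyridine (3 equiv), pyridine–DMF, 0 °C to rt; aq NaHCO3; Sephadex LH-20
Reagents that add atoms: sulfur trioxide–pyridine complex, [O-]S(=O)(=O)[n+]1ccccc1; NaHCO3, [Na+].OC([O-])=O
Why: O-sulfation of phenols with an amine–SO3 complex takes the acidic 7-OH and the free 3'-OH, whereas the 5-OH is locked in a hydrogen bond to the C4 carbonyl and is known to resist a small excess of reagent.

**Step 11**
Reactants: 19 disodium 4',5'-di-O-benzyltricetin 7,3'-disulfate
Product: 21 tricetin 7,3'-disulfate, via disodium salt 20 (not isolated)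
Conditions: H2 (1 atm), 10% Pd/C, MeOH–H2O, rt; filter; Dowex 50WX8 (H+ form), H2O, 0–5 °C; freeze-dry
Reagents that add atoms: none
Why: Catalytic hydrogenolysis of aryl benzyl ethers leaves aryl sulfate salts and the flavone C2–C3 double bond intact at atmospheric pressure, and cold cation exchange replaces sodium by protons before the acid has time to hydrolyse itself.

**Compound list**

1 | methyl gallate | COC(=O)c1cc(O)c(O)c(O)c1 | starting material
2 | benzyl bromide | BrCc1ccccc1 | starting material
3 | methyl 3,4-bis(benzyloxy)-5-hydroxybenzoate | COC(=O)c1cc(O)c(OCc2ccccc2)c(OCc2ccccc2)c1 | intermediate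
4 | methyl 3,4-bis(benzyloxy)-5-(methoxymethoxy)benzoate | COC(=O)c1cc(OCOC)c(OCc2ccccc2)c(OCc2ccccc2)c1 | intermediate
5 | [3,4-bis(benzyloxy)-5-(methoxymethoxy)phenyl]methanol | OCc1cc(OCOC)c(OCc2ccccc2)c(OCc2ccccc2)c1 | intermediate
6 | 3,4-bis(benzyloxy)-5-(methoxymethoxy)benzaldehyde | O=Cc1cc(OCOC)c(OCc2ccccc2)c(OCc2ccccc2)c1 | intermediate
7 | 1,2-bis(benzyloxy)-5-(2,2-dibromoethenyl)-3-(methoxymethoxy)benzene | BrC(Br)=Cc1cc(OCOC)c(OCc2ccccc2)c(OCc2ccccc2)c1 | intermediate
8 | lithium [3,4-bis(benzyloxy)-5-(methoxymethoxy)phenyl]acetylide (not isolated) | [Li]C#Cc1cc(OCOC)c(OCc2ccccc2)c(OCc2ccccc2)c1 | intermediate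
9 | 3-[3,4-bis(benzyloxy)-5-(methoxymethoxy)phenyl]-N-methoxy-N-methylprop-2-ynamide | CON(C)C(=O)C#Cc1cc(OCOC)c(OCc2ccccc2)c(OCc2ccccc2)c1 | intermediate
10 | 4-hydroxy-6-methyl-2H-pyran-2-one (triacetic lactone) | Cc1cc(O)cc(=O)o1 | starting material
11 | dilithiated triacetic lactone, lithium on O4 and on the 6-methylene carbon (not isolated) | [Li]Cc1cc(O[Li])cc(=O)o1 | intermediate
12 | dilithium tetrahedral adduct of 11 and 9, racemic and transient (not isolated) | [Li]OC(Cc1cc(O[Li])cc(=O)o1)(N(C)OC)C#Cc1cc(OCOC)c(OCc2ccccc2)c(OCc2ccccc2)c1 | intermediate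
13 | 4-hydroxy-6-{4-[3,4-bis(benzyloxy)-5-(methoxymethoxy)phenyl]-2-oxobut-3-yn-1-yl}-2H-pyran-2-one | O=C(Cc1cc(O)cc(=O)o1)C#Cc1cc(OCOC)c(OCc2ccccc2)c(OCc2ccccc2)c1 | intermediate
14 | methyl 9-[3,4-bis(benzyloxy)-5-(methoxymethoxy)phenyl]-3,5,7-trioxonon-8-ynoate, present as its magnesium enolate and drawn neutral (not isolated) | COC(=O)CC(=O)CC(=O)CC(=O)C#Cc1cc(OCOC)c(OCc2ccccc2)c(OCc2ccccc2)c1 | intermediate
15 | 3-[3,4-bis(benzyloxy)-5-(methoxymethoxy)phenyl]-1-(2,4,6-trihydroxyphenyl)prop-2-yn-1-one, present as its magnesium phenoxide and drawn neutral (not isolated) | O=C(C#Cc1cc(OCOC)c(OCc2ccccc2)c(OCc2ccccc2)c1)c1c(O)cc(O)cc1O | intermediate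
16 | 2-[3,4-bis(benzyloxy)-5-(methoxymethoxy)phenyl]-5,7-dihydroxy-4H-chromen-4-one | O=c1cc(-c2cc(OCOC)c(OCc3ccccc3)c(OCc3ccccc3)c2)oc2cc(O)cc(O)c12 | intermediate
17 | 2-[3,4-bis(benzyloxy)-5-hydroxyphenyl]-5,7-dihydroxy-4H-chromen-4-one | O=c1cc(-c2cc(O)c(OCc3ccccc3)c(OCc3ccccc3)c2)oc2cc(O)cc(O)c12 | intermediate
18 | bis(pyridinium) 4',5'-di-O-benzyltricetin 7,3'-disulfate (not isolated) | c1cc[nH+]cc1.c1cc[nH+]cc1.O=c1cc(-c2cc(OS(=O)(=O)[O-])c(OCc3ccccc3)c(OCc3ccccc3)c2)oc2cc(OS(=O)(=O)[O-])cc(O)c12 | intermediate
19 | disodium 4',5'-di-O-benzyltricetin 7,3'-disulfate | [Na+].[Na+].O=c1cc(-c2cc(OS(=O)(=O)[O-])c(OCc3ccccc3)c(OCc3ccccc3)c2)oc2cc(OS(=O)(=O)[O-])cc(O)c12 | intermediate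
20 | disodium tricetin 7,3'-disulfate (not isolated) | [Na+].[Na+].O=c1cc(-c2cc(O)c(O)c(OS(=O)(=O)[O-])c2)oc2cc(OS(=O)(=O)[O-])cc(O)c12 | intermediate
21 | tricetin 7,3'-disulfate | O=c1cc(-c2cc(O)c(O)c(OS(=O)(=O)O)c2)oc2cc(OS(=O)(=O)O)cc(O)c12 | target

Total step count: 11
Longest linear sequence: 11 steps, from 1 to 21; lactone 10 enters unchanged at step 7.

**Steps most likely to fail**

**1. Step 8 (carries the label).**
- **What may go wrong:** the opened chain may fold in the aldol sense. A chain carbon may add to the triple bond. The phenoxide may close a five-membered ring. The ynone may oligomerise under methoxide.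
- **Fallback:** it uses only known chemistry, sets out from 9 and comes back at 17, so ring A is bought and not built.
- Commercial phloroglucinol is treated with MOMCl and iPr2NEt to give 1,3,5-tris(methoxymethoxy)benzene F1.
- n-BuLi in THF at 0 °C lithiates F1 between two MOM ethers to give 2,4,6-tris(methoxymethoxy)phenyllithium F2.
- Addition of this aryllithium to amide 9 (Weinreb ketone synthesis) gives the fully MOM-protected aryl ynone F3.
- HCl in MeOH strips all four MOM groups to give the trihydroxyphenyl ynone F4.
- K2CO3 in refluxing acetone closes ring C 6-endo-dig to give 17. Any material that cyclises already under the acid ends at the same compound.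

**2. Step 7.**
- **What may go wrong:** the dianion may add in a conjugate rather than carbonyl fashion to the propiolic amide. The dianion may be poorly soluble. The liberated amine may add to the ynone during the quench.
- **Fallback:** it replaces acylation by carbonyl addition and oxidation, sets out from 7 (with 10) and comes back at 13.
- Dibromoalkene 7 is converted with n-BuLi into acetylide 8, and DMF is added to give 3-[3,4-bis(benzyloxy)-5-(methoxymethoxy)phenyl]prop-2-ynal F5.
- Dianion 11 adds to the aldehyde carbonyl, a known reaction of this dianion, to give the racemic propargylic alcohol F6.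
- MnO2 or Dess–Martin periodinane oxidises this alcohol to ynone 13.

**3. Step 10.**
- **What may go wrong:** sulfation of the flanked 3'-OH may be incomplete. The 5-OH may be slowly sulfated by excess reagent. The very polar salts may be hard to separate.
- **Fallback:** it carries the sulfates as neutral diesters that can be chromatographed on silica, sets out from 17 and comes back at 21.
- 2,2,2-Trichloroethyl chlorosulfate with Et3N and DMAP in THF gives the bis(2,2,2-trichloroethyl sulfate) diester F7.
- Pd/C with HCO2NH4 in MeOH removes both trichloroethyl groups and both benzyl ethers in one operation to give diammonium tricetin 7,3'-disulfate F8.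
- Cold passage through the H+ form of the cation-exchange resin gives 21.

**Further compounds**

F1 | step 8 | 1,3,5-tris(methoxymethoxy)benzene | COCOc1cc(OCOC)cc(OCOC)c1
F2 | step 8 | 2,4,6-tris(methoxymethoxy)phenyllithium | [Li]c1c(OCOC)cc(OCOC)cc1OCOC
F3 | step 8 | 3-[3,4-bis(benzyloxy)-5-(methoxymethoxy)phenyl]-1-[2,4,6-tris(methoxymethoxy)phenyl]prop-2-yn-1-one | O=C(C#Cc1cc(OCOC)c(OCc2ccccc2)c(OCc2ccccc2)c1)c1c(OCOC)cc(OCOC)cc1OCOC
F4 | step 8 | 3-[3,4-bis(benzyloxy)-5-hydroxyphenyl]-1-(2,4,6-trihydroxyphenyl)prop-2-yn-1-one | O=C(C#Cc1cc(O)c(OCc2ccccc2)c(OCc2ccccc2)c1)c1c(O)cc(O)cc1O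
F5 | step 7 | 3-[3,4-bis(benzyloxy)-5-(methoxymethoxy)phenyl]prop-2-ynal | O=CC#Cc1cc(OCOC)c(OCc2ccccc2)c(OCc2ccccc2)c1
F6 | step 7 | 4-hydroxy-6-{4-[3,4-bis(benzyloxy)-5-(methoxymethoxy)phenyl]-2-hydroxybut-3-yn-1-yl}-2H-pyran-2-one (racemic) | OC(Cc1cc(O)cc(=O)o1)C#Cc1cc(OCOC)c(OCc2ccccc2)c(OCc2ccccc2)c1
F7 | step 10 | 4',5'-di-O-benzyltricetin 7,3'-bis(2,2,2-trichloroethyl sulfate) | O=c1cc(-c2cc(OS(=O)(=O)OCC(Cl)(Cl)Cl)c(OCc3ccccc3)c(OCc3ccccc3)c2)oc2cc(OS(=O)(=O)OCC(Cl)(Cl)Cl)cc(O)c12
F8 | step 10 | diammonium tricetin 7,3'-disulfate | [NH4+].[NH4+].O=c1cc(-c2cc(O)c(O)c(OS(=O)(=O)[O-])c2)oc2cc(OS(=O)(=O)[O-])cc(O)c12
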